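The runs are calculated on assumed constants; scatter was added.

After 40.0 h the south-east flask showed 41.8% target and 0.6% substrate, so 57.6% of the substrate charged was a leftover that my readings did not name; after 5.00 d the same gap in the south flask was 39.8%.

| setting | south-east | south | flask |
|---|---|---|---|
| substrate | 0.071 M | 0.14 M | 0.071 M |
| partner | 0.80 equiv | 0.80 equiv | 0.800 equiv |
| gas | 44 mM (held) | 44 mM (held) | 44 mM (held) |
| remark | the very flask that is asked about, followed so far | run made earlier |  |
| time |  |  | 5.0 d |

south-east run (percent of the substrate charged)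

| time / h | intermediate / % | target / % | substrate / % |
|---|---|---|---|
| 0.500 | 16.7 | 0 | 75.0 |
| 1.00 | 25.0 | 2.0 | 53.6 |
| 2.00 | 29.6 | 7.8 | 24.6 |
| 4.00 | 19.8 | 21.6 | 2.9 |
| 8.00 | 3.2 | 38.5 | 0 |
| 20.0 | 0.2 | 42.2 | 0.2 |
| 40.0 | 0 | 41.8 | 0.6 |

south run (percent of the substrate charged)

| time / d | intermediate / % | target / % | substrate / % |
|---|---|---|---|
| 0.0556 | 42.3 | 3.7 | 37.0 |
| 0.104 | 45.5 | 10.5 | 16.3 |
| 0.250 | 22.0 | 38.3 | 0.4 |
| 0.500 | 1.5 | 58.6 | 0 |
| 1.04 | 0 | 60.3 | 0.2 |
| 2.50 | 0 | 60.6 | 0 |
| 5.00 | 0.1 | 60.1 | 0 |

(scatter of a reading: 0.3 percentage points)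

- time up to 5.0 d at which intermediate stands highest
- the amount of intermediate, in percent of the substrate charged, at that time

- at the start none of the gas is in solution

I took that gap for substrate lost by a rival path, and so I assumed that in these flasks, with gas held, the peak of intermediate follows p/(p + K), where p is the partner concentration as charged. The highest south reading of intermediate, 45.5% at a partner concentration of 0.112 M, gave K = 0.134 M, my half-peak concentration, the partner concentration at which this curve stands at half the substrate charged. The south-east flask has p = 0.0568 M, so I reckoned a peak of 29.7%, and I placed it near that flask's highest reading, at 0.083 d.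

The forecast said 30% at 0.087 d, by “Setting formation equal to loss”.

The flask gave 29.5% at 0.0799 d.

    substrate + partner → intermediate (k = 0.00210 /M/s)
    second reagent + intermediate → target (k = 0.00380 /M/s)
    substrate + second reagent → side product (k = 0.0110 /M/s)
    gas ⇌ second reagent, rate k4*(csat - [second reagent]) (kL = 2.00 × 10⁻⁴ /s)

My reckoning from K stood 0.20 percentage points above that peak. One more flask, like this one but with 1.40 equiv of partner, has p = 0.0994 M, lower than K, and the same curve gives it a peak of 42.6%. In that flask substrate, the limiting reagent, stood at 0% and partner at 57.6% of its charge after 5.00 d, and the peak of intermediate had been 43.7%.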